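Does ash, left for 120 min, end with more product than elm, stopped at 40 min? The two flasks have the same charges, so the question is what the extra time is worth.

the same everywhere: starting material 0.070 M; free catalyst 0.35 mM; second catalyst 50 µM

| flask | solid reagent | remark | time |
|---|---|---|---|
| Tuesday's | 0.070 M | run made earlier |  |
| Monday's | 0.16 M | run made earlier |  |
| ash | 0.105 M |  | 120 min |
| elm | 0.105 M |  | 40 min |

| Tuesday's: time / min | Tuesday's: product / % | Monday's: time / min | Monday's: product / % |
|---|---|---|---|
| 3.00 | 1 | 3.00 | 2 |
| 5.00 | 1 | 5.00 | 0 |
| 8.00 | 2 | 8.00 | 3 |
| 12.0 | 6 | 12.0 | 6 |
| 15.0 | 9 | 15.0 | 10 |
| 25.0 | 17 | 25.0 | 14 |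
| 40.0 | 25 | 40.0 | 27 |

(standard deviation of a reading: 1.5 percentage points)

- given per volume of solution although it is solid: solid reagent
- at the start none of the solid reagent is in solution

- which of the two ends with the higher amount of product, in percent of the starting material charged ("neither" if they lie within 2 percentage points) (ash / elm / neither)
- product at the end, in percent of the starting material charged, ash
- product at the end, in percent of the starting material charged, elm

Tuesday's and Monday's runs hold 1.00 and 2.29 equivalents of solid reagent, yet at 40.0 min they differ by 2 percentage points, against a scatter of 1.5 points per reading. Ash and elm hold 1.50 equivalents, between those two, so we read elm off the mean of the runs, 26.0%.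

The bench rule for ash is a straight line. From the mean 2.50% at 8.00 min, the slope is 0.00734 min⁻¹ of the charge, which gives 84.8% at 120 min. But that time is 3.00 times the last reading, and between the two the line keeps the rate fixed while the charge not yet product falls by a factor of 4.87. The readings show no clear curvature beyond their scatter, so this is our judgement, not a reading: we take the rate to follow what is not yet product.

We therefore carry the pseudo-first-order constant k, the fraction of the unconverted charge that becomes product each minute, as read from the two means, 0.00862 min⁻¹. It gives ash 62.9%, which is more than elm's 26.0%.

The forecast says ash, with 66% for ash and 26% for elm, and states: “Extrapolating to 120 min is the uncertain step”; its ash figure stands above our 62.9%.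

The flask gives 63.7% for ash and 25.8% for elm, so ash ends higher. At its end, ash holds 24.8% starting material and 11.5% intermediate, together 36.3% not yet product. Started from ash's 38.0% at 60.0 min, k gives 63.0% at 120 min.

    coupling partner + second catalyst + intermediate → second catalyst + product (k = 9020 M⁻² min⁻¹)
    solid reagent ⇌ coupling partner, rate k2*(cs2 - [coupling partner]) while solid is left; crystals form when [coupling partner] > cs2 (solubility = 0.0630 M, k = 1.83 min⁻¹)
    starting material + free catalyst ⇌ free catalyst + intermediate (K = 0.567, k = 140 M⁻¹ min⁻¹)

A neighbour of elm has 4.00 times the second catalyst. If k scaled with it, k would be 0.0345 min⁻¹, giving 67.6% at 40 min. The computed flask gives 58.1%, less than that, with 33% starting material and 9.18% intermediate left.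

The earlier runs and the new flask were computed for substances that don't exist; noise was put on by code.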